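**Plan**
- Retrosynthesis: the thirteen hydroxyls are masked as methyl ethers (20). The ring B–O–ring C ether is cut first (phenol 14 + bromide 19). Ring D is then opened at its C3–C4 bond to the open-chain keto ester 10.
- Keto ester 10 is cut at chain C4–C5 (γ-acylation of a dienolate by a ring E aryloxyacetamide) and at the C3–O enol ether bond (oxa-Michael addition of the ring C phenol to methyl but-2-ynoate).
- Enabling feature: ring D carries the ring E aryloxy group at C4 between hydroxyls at C3 and C5, and the ring C ether oxygen at C1. This is the oxygen pattern of a folded 6-aryloxy-3,5-dioxohexanoate whose C3 oxygen is already an aryl enol ether, so both crowded ether oxygens of ring D can be attached to non-aromatic carbons before the ring exists.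
- Forward: ring C phenol 5 (three steps from 1) → enol ether 7 → keto ester 10 → ring D by Claisen closure (12) → methylation, debenzylation (14) → coupling with the separately made ring A–B bromide 19 → global demethylation.
- Stereochemistry: the target has no stereocentre. The only stereo-element on the way, the E enol ether of 7 and 10, should come from thermodynamic control in the oxa-Michael step and vanishes on aromatisation.

Key step: step 7

Remark: rings are lettered A (2,4,6-trihydroxyphenyl end) to E (3,4,5-trihydroxyphenyl end); ring D is numbered from the carbon bearing the ring C ether oxygen, and the hexenoate chain from the ester carbon (C1) to the aryloxy-bearing carbon (C6). Compounds 1, 6, 8, 15 and 18 are taken as purchased.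

**Step 1**
Reactants: 1 3,4,5-trimethoxyphenol
Product: 2 5-(benzyloxy)-1,2,3-trimethoxybenzene
Conditions: BnBr, K2CO3, DMF, rt
Reagents that add atoms: benzyl bromide BrCc1ccccc1
Why: Williamson ether synthesis, the phenoxide displacing bromide from the benzylic halide; benzyl is the one ether that can later be removed without touching the methyl ethers.

**Step 2**
Reactants: 2 5-(benzyloxy)-1,2,3-trimethoxybenzene
Product: 3 6-(benzyloxy)-2,3,4-trimethoxybenzaldehyde
Conditions: POCl3, DMF, 0 → 60 °C; then H2O
Reagents that add atoms: N,N-dimethylformamide CN(C)C=O; water O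
Why: Vilsmeier–Haack formylation, in which the two equivalent free positions of 2 are each ortho to two alkoxy groups and para to a third, and the first formyl group deactivates the ring against a second.

**Step 3**
Reactants: 3 6-(benzyloxy)-2,3,4-trimethoxybenzaldehyde
Product: 5 6-(benzyloxy)-2,3,4-trimethoxyphenol, via aryl formate 4 (not isolated)
Conditions: mCPBA, CH2Cl2, 0 °C → rt; then K2CO3 (cat.), MeOH, rt
Reagents that add atoms: 3-chloroperoxybenzoic acid OOC(=O)c1cccc(Cl)c1
Why: Baeyer–Villiger (Dakin-type) oxidation, in which the electron-rich aryl group of an ortho/para-alkoxy benzaldehyde migrates in preference to hydride, followed by base-catalysed methanolysis of the formate that leaves the benzyl ether alone.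

**Step 4**
Reactants: 5 6-(benzyloxy)-2,3,4-trimethoxyphenol; 6 methyl but-2-ynoate
Product: 7 methyl (E)-3-[6-(benzyloxy)-2,3,4-trimethoxyphenoxy]but-2-enoate
Conditions: K2CO3 (0.5 equiv), DMF, 70 °C
Reagents that add atoms: none
Why: Oxa-Michael addition of the phenoxide to the β-carbon of the ynoate, with proton transfer regenerating the base; the E isomer (ester trans to the aryloxy group) is expected as the thermodynamically preferred enol ether.

**Step 5**
Reactants: 1 3,4,5-trimethoxyphenol; 8 2-chloro-N-methoxy-N-methylacetamide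
Product: 9 N-methoxy-N-methyl-2-(3,4,5-trimethoxyphenoxy)acetamide
Conditions: K2CO3, KI (cat.), acetone, reflux
Reagents that add atoms: none
Why: Williamson ether synthesis with an α-chloro amide, an SN2 displacement accelerated by the adjacent carbonyl group and by iodide catalysis, which places the ring E oxygen on an sp3 carbon.

**Step 6**
Reactants: 7 methyl (E)-3-[6-(benzyloxy)-2,3,4-trimethoxyphenoxy]but-2-enoate; 9 N-methoxy-N-methyl-2-(3,4,5-trimethoxyphenoxy)acetamide
Product: 10 methyl (E)-3-[6-(benzyloxy)-2,3,4-trimethoxyphenoxy]-5-oxo-6-(3,4,5-trimethoxyphenoxy)hex-2-enoate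
Conditions: LiN(iPr)2 (1.1 equiv), THF, −78 °C; then 9, −78 → −40 °C; AcOH, −78 °C
Reagents that add atoms: none
Why: Vinylogous Claisen acylation, in which the γ-deprotonated 3-aryloxybut-2-enoate should react at its γ-carbon as 3-alkoxy analogues do, and the chelated tetrahedral adduct of the Weinreb amide prevents a second addition and releases the ketone only on the cold acidic quench, with the E geometry retained.

**Step 7**
Reactants: 10 methyl (E)-3-[6-(benzyloxy)-2,3,4-trimethoxyphenoxy]-5-oxo-6-(3,4,5-trimethoxyphenoxy)hex-2-enoate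
Product: 12 5-[6-(benzyloxy)-2,3,4-trimethoxyphenoxy]-2-(3,4,5-trimethoxyphenoxy)benzene-1,3-diol, via cyclohexenedione tautomer 11 (not isolated)
Conditions: LiN(SiMe3)2 (3 equiv), THF, −78 → 0 °C; then 1 M HCl
Reagents that add atoms: none
Why: The first equivalent of LiN(SiMe3)2 removes a C4 proton to give the extended enolate and the second removes a C6 proton, acidified by the ketone and the aryloxy group, so that the terminal carbanion of the dianion adds to the ester carbonyl (chain C6 to C1, the D4–D3 bond) and methoxide is expelled. This is an intramolecular Claisen (Dieckmann-type) condensation, and the closest known reaction type is the base-mediated closure of 3,5-dioxohexanoates and their 3-enol ethers to phloroglucinols and resorcinols. Ring D closes in a 6-exo-trig mode, the attacked C=O bond lying outside the new ring, and the enolate of cyclohexenedione 11 is deprotonated at once by the released methoxide to the bis-phenoxide of 12, which makes the closure irreversible. No stereocentre is formed and the enol ether geometry disappears on aromatisation. The step needs acylation at carbon and not at the enolate oxygen (which would give a 4-aryloxypyran-2-one) and retention of the ring C aryloxy group: the dianion reacts at its most basic site C6, the E enol ether already holds the ester and the ketone arm cis, the silylamide base does not add to C3, and loss of aryloxide from the C4 anion would require an allenoate.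

**Step 8**
Reactants: 12 5-[6-(benzyloxy)-2,3,4-trimethoxyphenoxy]-2-(3,4,5-trimethoxyphenoxy)benzene-1,3-diol
Product: 13 1-(benzyloxy)-2-[3,5-dimethoxy-4-(3,4,5-trimethoxyphenoxy)phenoxy]-3,4,5-trimethoxybenzene
Conditions: Me2SO4, K2CO3, acetone, reflux
Reagents that add atoms: dimethyl sulfate COS(=O)(=O)OC
Why: Williamson-type O-methylation of both phenols with the hard electrophile dimethyl sulfate, as is usual for phloroglucinol ethers where softer halides risk C-alkylation.

**Step 9**
Reactants: 13 1-(benzyloxy)-2-[3,5-dimethoxy-4-(3,4,5-trimethoxyphenoxy)phenoxy]-3,4,5-trimethoxybenzene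
Product: 14 2-[3,5-dimethoxy-4-(3,4,5-trimethoxyphenoxy)phenoxy]-3,4,5-trimethoxyphenol
Conditions: H2 (1 atm), 10% Pd/C, EtOAc–MeOH, rt
Reagents that add atoms: none
Why: Hydrogenolysis of the single benzyl ether over palladium on carbon, to which methyl and diaryl ethers are inert, so only the ring C hydroxyl is set free.

**Step 10**
Reactants: 15 2-bromo-6-methoxyphenol
Product: 16 2-bromo-4-iodo-6-methoxyphenol
Conditions: N-iodosuccinimide, MeCN, 0 °C → rt
Reagents that add atoms: N-iodosuccinimide O=C1CCC(=O)N1I
Why: Electrophilic aromatic iodination, the hydroxyl group being the strongest director and its para position the only ortho or para site still open.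

**Step 11**
Reactants: 16 2-bromo-4-iodo-6-methoxyphenol
Product: 17 1-bromo-5-iodo-2,3-dimethoxybenzene
Conditions: MeI, K2CO3, acetone, reflux
Reagents that add atoms: iodomethane CI
Why: Williamson ether synthesis on a simple phenol.

**Step 12**
Reactants: 17 1-bromo-5-iodo-2,3-dimethoxybenzene; 18 2,4,6-trimethoxyphenol
Product: 19 1-bromo-2,3-dimethoxy-5-(2,4,6-trimethoxyphenoxy)benzene
Conditions: CuI (10 mol %), picolinic acid (20 mol %), K3PO4, DMSO, 80 °C, argon; 17 in slight excess
Reagents that add atoms: none
Why: Ullmann-type diaryl ether synthesis, in which the C–I bond (no ortho substituent) should react well before the C–Br bond flanked by a methoxy group, and the CuI/picolinic acid system tolerates the doubly ortho-substituted phenoxide of 18.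

**Step 13**
Reactants: 14 2-[3,5-dimethoxy-4-(3,4,5-trimethoxyphenoxy)phenoxy]-3,4,5-trimethoxyphenol; 19 1-bromo-2,3-dimethoxy-5-(2,4,6-trimethoxyphenoxy)benzene
Product: 20 tridecamethyl ether of the target (rings A–E fully O-methylated)
Conditions: CuI (20 mol %), picolinic acid (40 mol %), K3PO4, DMSO, 100 °C, argon
Reagents that add atoms: none
Why: Ullmann-type diaryl ether synthesis under CuI/picolinic acid catalysis, which suits electron-rich and ortho-substituted partners; each partner here has only one ortho substituent, the doubly flanked ethers of rings A, C and D having been made earlier.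

**Step 14**
Reactants: 20 tridecamethyl ether of the target
Product: 21 CNP0228612.0 (target, thirteen free hydroxyls)
Conditions: BBr3 (excess), CH2Cl2, −78 °C → rt; then MeOH, H2O; work-up under argon
Reagents that add atoms: none
Why: Lewis acid-mediated cleavage of aryl methyl ethers, in which BBr3 complexes each methoxy oxygen and bromide removes the methyl group as bromomethane, while the diaryl ether C–O bonds offer no SN2 site and should survive; hydrolysis of the aryl borates frees the hydroxyls.

**Compound list**
1 | 3,4,5-trimethoxyphenol | COc1cc(O)cc(OC)c1OC | starting material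
2 | 5-(benzyloxy)-1,2,3-trimethoxybenzene | COc1cc(OCc2ccccc2)cc(OC)c1OC | intermediate
3 | 6-(benzyloxy)-2,3,4-trimethoxybenzaldehyde | O=Cc1c(OCc2ccccc2)cc(OC)c(OC)c1OC | intermediate
4 | 6-(benzyloxy)-2,3,4-trimethoxyphenyl formate | O=COc1c(OCc2ccccc2)cc(OC)c(OC)c1OC | intermediate
5 | 6-(benzyloxy)-2,3,4-trimethoxyphenol | Oc1c(OCc2ccccc2)cc(OC)c(OC)c1OC | intermediate
6 | methyl but-2-ynoate | CC#CC(=O)OC | starting material
7 | methyl (E)-3-[6-(benzyloxy)-2,3,4-trimethoxyphenoxy]but-2-enoate | COC(=O)/C=C(/Oc1c(OCc2ccccc2)cc(OC)c(OC)c1OC)C | intermediate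
8 | 2-chloro-N-methoxy-N-methylacetamide | CON(C)C(=O)CCl | starting material
9 | N-methoxy-N-methyl-2-(3,4,5-trimethoxyphenoxy)acetamide | CON(C)C(=O)COc1cc(OC)c(OC)c(OC)c1 | intermediate
10 | methyl (E)-3-[6-(benzyloxy)-2,3,4-trimethoxyphenoxy]-5-oxo-6-(3,4,5-trimethoxyphenoxy)hex-2-enoate | COC(=O)/C=C(/Oc1c(OCc2ccccc2)cc(OC)c(OC)c1OC)CC(=O)COc1cc(OC)c(OC)c(OC)c1 | intermediate
11 | 5-[6-(benzyloxy)-2,3,4-trimethoxyphenoxy]-2-(3,4,5-trimethoxyphenoxy)cyclohex-4-ene-1,3-dione (racemic at C2, transient) | O=C1C=C(Oc2c(OCc3ccccc3)cc(OC)c(OC)c2OC)CC(=O)C1Oc1cc(OC)c(OC)c(OC)c1 | intermediate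
12 | 5-[6-(benzyloxy)-2,3,4-trimethoxyphenoxy]-2-(3,4,5-trimethoxyphenoxy)benzene-1,3-diol | Oc1cc(Oc2c(OCc3ccccc3)cc(OC)c(OC)c2OC)cc(O)c1Oc1cc(OC)c(OC)c(OC)c1 | intermediate
13 | 1-(benzyloxy)-2-[3,5-dimethoxy-4-(3,4,5-trimethoxyphenoxy)phenoxy]-3,4,5-trimethoxybenzene | COc1cc(Oc2c(OCc3ccccc3)cc(OC)c(OC)c2OC)cc(OC)c1Oc1cc(OC)c(OC)c(OC)c1 | intermediate
14 | 2-[3,5-dimethoxy-4-(3,4,5-trimethoxyphenoxy)phenoxy]-3,4,5-trimethoxyphenol | COc1cc(Oc2c(O)cc(OC)c(OC)c2OC)cc(OC)c1Oc1cc(OC)c(OC)c(OC)c1 | intermediate
15 | 2-bromo-6-methoxyphenol | COc1cccc(Br)c1O | starting material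
16 | 2-bromo-4-iodo-6-methoxyphenol | COc1cc(I)cc(Br)c1O | intermediate
17 | 1-bromo-5-iodo-2,3-dimethoxybenzene | COc1cc(I)cc(Br)c1OC | intermediate
18 | 2,4,6-trimethoxyphenol | COc1cc(OC)c(O)c(OC)c1 | starting material
19 | 1-bromo-2,3-dimethoxy-5-(2,4,6-trimethoxyphenoxy)benzene | COc1cc(OC)c(Oc2cc(OC)c(OC)c(Br)c2)c(OC)c1 | intermediate
20 | tridecamethyl ether of the target | COc1cc(OC)c(Oc2cc(OC)c(OC)c(Oc3cc(OC)c(OC)c(OC)c3Oc3cc(OC)c(Oc4cc(OC)c(OC)c(OC)c4)c(OC)c3)c2)c(OC)c1 | intermediate
21 | CNP0228612.0 | Oc1cc(O)c(Oc2cc(O)c(O)c(Oc3cc(O)c(O)c(O)c3Oc3cc(O)c(Oc4cc(O)c(O)c(O)c4)c(O)c3)c2)c(O)c1 | target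

**Step count**
Total: 14 steps. Longest linear sequence: 10 steps (1, 2, 3, 4, 6, 7, 8, 9, 13, 14).

**Steps most likely to fail**

Step 7. Closure through the enolate oxygen to the pyranone, incomplete second deprotonation, or exchange of the ring C aryloxide by released methoxide at C3 may outrun C-acylation. The fallback takes ring D as a ready-made arene. Purchased 4-bromo-2,6-dimethoxyphenol and (3,4,5-trimethoxyphenyl)boronic acid would be joined by Chan–Lam coupling (Cu(OAc)2, pyridine, 4 Å molecular sieves, CH2Cl2, air, rt) to 5-bromo-1,3-dimethoxy-2-(3,4,5-trimethoxyphenoxy)benzene F1. Its unflanked C–Br bond would then be coupled with phenol 5 under the Ullmann conditions of step 13. The fallback sets out from 5 and comes back to the route at 13.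

Step 13. Slow oxidative addition of the electron-rich, ortho-methoxy bromide and oxidative degradation of the electron-rich phenoxide at 100 °C may stall the coupling. The fallback reverses the polarity of ring B. Bromide 19 would be converted (nBuLi, THF, −78 °C; B(OiPr)3; aq. HCl) into [2,3-dimethoxy-5-(2,4,6-trimethoxyphenoxy)phenyl]boronic acid F2. F2 would be coupled with phenol 14 at room temperature by Chan–Lam etherification (Cu(OAc)2, pyridine, 4 Å molecular sieves, CH2Cl2, air). The fallback sets out from 19 and comes back at 20.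

Step 6. Proton transfer from the α-aryloxy amide to the dienolate, attack through the α-carbon, or lactonisation of the product during work-up may erode the acylation. The fallback replaces acylation by aldol addition and oxidation. Weinreb amide 9 would be reduced (iBu2AlH, THF, −78 °C) to (3,4,5-trimethoxyphenoxy)acetaldehyde F3. The lithium dienolate of 7 (LiN(iPr)2, THF, −78 °C, cold AcOH quench) should add to F3 at its γ-carbon, as 3-alkoxybut-2-enoate dienolates do with aldehydes, giving racemic methyl (E)-3-[6-(benzyloxy)-2,3,4-trimethoxyphenoxy]-5-hydroxy-6-(3,4,5-trimethoxyphenoxy)hex-2-enoate F4. Dess–Martin periodinane (CH2Cl2, NaHCO3) would oxidise F4 to the ketone. The fallback sets out from 9 (and 7) and comes back at 10.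

**Further compounds**
F1 | step 7 | 5-bromo-1,3-dimethoxy-2-(3,4,5-trimethoxyphenoxy)benzene | COc1cc(Br)cc(OC)c1Oc1cc(OC)c(OC)c(OC)c1
F2 | step 13 | [2,3-dimethoxy-5-(2,4,6-trimethoxyphenoxy)phenyl]boronic acid | COc1cc(OC)c(Oc2cc(OC)c(OC)c(B(O)O)c2)c(OC)c1
F3 | step 6 | (3,4,5-trimethoxyphenoxy)acetaldehyde | O=CCOc1cc(OC)c(OC)c(OC)c1
F4 | step 6 | methyl (E)-3-[6-(benzyloxy)-2,3,4-trimethoxyphenoxy]-5-hydroxy-6-(3,4,5-trimethoxyphenoxy)hex-2-enoate (racemic) | COC(=O)/C=C(/Oc1c(OCc2ccccc2)cc(OC)c(OC)c1OC)CC(O)COc1cc(OC)c(OC)c(OC)c1
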